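**Structural features**

Target 11 is a tetrabrominated 2-phenoxyphenol. It has two benzene rings, ring A (C1 to C6) and ring B (C1' to C6'), joined only by the ether oxygen between C6 and C1'. Ring A carries the free hydroxyl at C1, bromine at C2 and C4, and the aryloxy group at C6, so C6, C1 and C2 form a contiguous O-aryl/OH/Br triad. Ring B carries bromine at C2' and C4', ortho and para to the ether oxygen. The molecule has no stereocentre, so no stereocentres stand next to each other and the problem is purely one of regiochemistry. The fragile groups are the four aryl C–Br bonds (lost to alkyllithiums, dissolving metals, hydrogenolysis, and zerovalent palladium or nickel catalysts) and the electron-rich phenol, which is easily over-halogenated or oxidised. The real difficulty is to place four bromines and two oxygen functions on defined carbons while making a diaryl ether flanked by ortho substituents on both rings, without a metal-catalysed C–O coupling that would also engage the C–Br bonds. The key step uses the fact that C6–C1–C2 of ring A corresponds to the γ-carbon, ketone carbon and α-carbon of a 4-aryloxy-3-oxobutanoate, and C3–C4(Br)–C5 to a symmetric bromomalonaldehyde unit. The ester left at C2, ortho to the C1 hydroxyl, is a placeholder that an ipso-bromination with loss of carbon dioxide converts into the last bromine.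

**Logic of the disconnections**

11 back to 9 (through 10). The C2–Br bond is cut and replaced by a C2–carboxyl bond. C2 is the ring carbon that a cyclocondensation delivers with a carbon substituent, and a carboxyl ortho to the C1 hydroxyl can be exchanged for bromine by ipso attack. The gain is that 11 becomes a salicylate, the natural product of a (3+3) ring synthesis. The demand is that electrophilic bromine reacts once, at C2 only, leaving C3 and C5 of ring A and C6' of ring B untouched; this calls for one equivalent, low temperature and a buffered medium.

9 back to 5 and 7 (through 8). The bonds C5–C6 and C2–C3 of ring A are cut. This separates a nucleophilic three-carbon piece (C6–C1–C2, with both oxygens and the ester) from an electrophilic one (C3–C4–C5, with the C4 bromine). The gain is large: ring A becomes two acyclic chains, the ether oxygen sits on a non-aromatic carbon, and because 7 is symmetric there is no orientation to control. The demand is that the terminal carbon of 5 bonds first, the central carbon closes the ring second, and the adduct aromatises, all under a Lewis acid that leaves aryl C–Br and aryl–O bonds alone.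

5 back to 4 and then 3. Two O–Si bonds are cut. By itself 3 is nucleophilic only at the carbon between its carbonyls; 5 is the neutral equivalent of its 1,3-dianion, with the highest nucleophilicity at the terminal carbon that becomes C6. The gain is a plain β-ketoester. The demand is a γ-deprotonation by a strong amide base in the presence of two aryl bromides and the acidic C3'–H between them, so the base is limited to about one equivalent at −78 °C and no alkyllithium is used.

3 back to 1 and 2. The bond between the ring B oxygen and the future C6 is cut while that carbon is still sp3. The ether is then made by a simple displacement at a primary carbon next to a ketone, and ring B arrives complete with both bromines. The gain is two purchasable compounds. The demand is that the phenoxide must win against self-condensation of 2, which is met by holding 2 as its enolate with a second equivalent of base.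

7 back to 6. One O–Si bond is cut. As a free enol, 6 is acidic enough to protonate 5 and to bind the Lewis acid; capping it gives a neutral electrophile with a silyloxy leaving group. The gain is a commercial starting material. The demand is mild silylation, exclusion of moisture and prompt use.

**Other disconnections considered**

Alternative 1: The cut runs through ring B at C1'–C2' and C5'–C6'. C2' to C5' with both bromines would come from 3,5-dibromo-2H-pyran-2-one A1, and C1' and C6' from the aryl ynol ether 1-(ethynyloxy)-2-methoxybenzene A2.
- Forward step: A1 acts as the diene in a (4+2) cycloaddition. The unsubstituted alkyne carbon should bond to C6 of A1 and the oxygen-bearing carbon to C3. The bridged lactone then aromatises by decarboxylative cycloreversion to 2,4-dibromo-1-(2-methoxyphenoxy)benzene A3. Ether cleavage to 2-(2,4-dibromophenoxy)phenol A4 and dibromination ortho and para to the hydroxyl would give 11.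
- In its favour: both ring B bromines come from A1 with no electrophilic bromination of ring B, and no aryl–oxygen coupling is needed. The endgame is a hydroxyl-directed dibromination at the only two open activated positions of ring A. This is at least the equal of the bromodecarboxylation of 10, and better in that it needs no placeholder group.
- Against it: the cycloaddition builds ring B, which can be bought complete as 1, so the strategic step creates little that is not already available. A2 is a hydrolytically and thermally sensitive ynol ether that needs its own two-step preparation, and pyranone cycloadditions need heat. The required orientation (oxygen next to bromine) depends on the polarisation of an unsymmetrical diene.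
- Comparison: structurally the chosen plan spends its ring synthesis on the more densely substituted ring A. Mechanistically the chosen step has no orientation question, whereas this one has one at the defining bond. In step count the two are about equal once A1 and A2 are prepared.

Alternative 2: The cuts are O–C1' and C2'–Br on ring B; no ring is built.
- Forward step: a fluoride source such as CsF would release 4-bromo-1,2-didehydrobenzene A6 from 4-bromo-2-(trimethylsilyl)phenyl trifluoromethanesulfonate A5. The potassium phenoxide of 3,5-dibromo-2-methoxyphenol A7 would add at C1'. The C2' aryl anion would take bromine from 1,2-dibromo-1,1,2,2-tetrachloroethane A8, giving 1,5-dibromo-3-(2,4-dibromophenoxy)-2-methoxybenzene A9. O-demethylation would then give 11.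
- In its favour: it is the most convergent of all the plans. The ether bond and one C–Br bond form in one operation, the phenol stays protected, and no transition metal touches the C–Br bonds. After the key step only one step remains, which is better than the chosen plan in step economy from that point.
- Against it: the C4' bromine is remote from the aryne bond and gives only a weak inductive bias. That bias points the right way, but the isomeric 2,5-dibromophenyl ether must be expected as well, and the two would be hard to separate. The aryl anion can be protonated instead of brominated. The phenoxide has open ring positions that A8 could brominate directly. A5 and A7 both need multistep preparation, and A5 needs an ortho-silylation by organolithium chemistry next to a para bromine.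
- Comparison: structurally it is the equal of the chosen plan or better, since both rings stay simple arenes. Mechanistically it is less controlled, with a regiochemical branch at the very bond that defines ring B. Overall step count is similar once A5 and A7 are included.

Alternative 3: The cuts are C1–C2 and C2–C3 of ring A. C2 and its bromine are removed as a one-carbon unit, leaving the five-membered silyl dienol ether 2-(2,4-dibromophenoxy)-3-(trimethylsilyloxy)cyclopenta-1,3-diene A11, which would be made from 2-(2,4-dibromophenoxy)cyclopent-2-en-1-one A10.
- Forward step: dibromocarbene A13, generated from bromoform A12 and an alkoxide base, would add to the silyl enol ether double bond. The dibromocyclopropane would open with loss of bromide and of the silyl group to a six-membered dienone, which would tautomerise to 2-bromo-6-(2,4-dibromophenoxy)phenol A14. Bromination para to the hydroxyl would give 11.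
- In its favour: the inserted carbon brings its bromine exactly to C2, so no placeholder group is needed, and the final bromination has only one activated open position. On both points this plan is equal to or better than the chosen one.
- Against it: A11 is a cyclopentadiene. It can shift hydrogen around the ring, which would exchange the roles of the two oxygen-bearing double bonds, and it can dimerise. Two electron-rich double bonds compete for the carbene, and addition at the aryloxy-substituted one would insert carbon between C5 and C6 and give a constitutional isomer. The conditions are strongly basic. A10 needs its own synthesis.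
- Comparison: both plans build ring A. The chosen plan does it from two open chains with a symmetric electrophile and no site-selectivity question. The carbene plan is more direct in principle but depends on an isomerically pure, unstable diene and on chemoselective cyclopropanation. The step count is about the same.

Key step: step 5

Assumption: the enol ether geometries of 4, 5, 7 and 8 are taken as immaterial because all are erased on aromatisation; 7 is drawn as its Z isomer, 8 as the E isomer that can cyclise, and 4 and 5 as isomer mixtures.

Step 1
Reactants: 1 2,4-dibromophenol; 2 methyl 4-chloro-3-oxobutanoate (methyl 4-chloroacetoacetate)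
Product: 3 methyl 4-(2,4-dibromophenoxy)-3-oxobutanoate
Conditions: NaH (2.2 equiv), THF–DMF, 0 °C to 60 °C; aq. HCl
Reagents that add atoms: none
Why: Williamson ether synthesis (SN2) at the primary chloromethyl carbon; the second equivalent of NaH holds 2 as its sodium enolate, so the phenoxide is not consumed by proton transfer and self-alkylation of 2 is suppressed; no stereocentre is formed.

Step 2
Reactants: 3 methyl 4-(2,4-dibromophenoxy)-3-oxobutanoate
Product: 4 methyl 4-(2,4-dibromophenoxy)-3-(trimethylsilyloxy)but-2-enoate (E/Z mixture)
Conditions: Me3SiCl (1.5 equiv), Et3N (1.6 equiv), toluene, 20 °C, 48 h; filtration under argon, concentration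
Reagents that add atoms: chlorotrimethylsilane, C[Si](C)(C)Cl
Why: O-silylation of the enolised β-ketoester under amine-base (soft enolisation) conditions gives the conjugated β-silyloxy enoate; it is hydrolytically labile and is taken on without chromatography.

Step 3
Reactants: 4 methyl 4-(2,4-dibromophenoxy)-3-(trimethylsilyloxy)but-2-enoate
Product: 5 4-(2,4-dibromophenoxy)-1-methoxy-1,3-bis(trimethylsilyloxy)buta-1,3-diene (mixture of double-bond isomers)
Conditions: LiN(iPr)2 (1.05 equiv), THF, −78 °C, 45 min; Me3SiCl (1.3 equiv), −78 °C to 20 °C; pentane, filtration, concentration
Reagents that add atoms: chlorotrimethylsilane, C[Si](C)(C)Cl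
Why: Kinetic γ-deprotonation of the vinylogous ester gives a lithium dienolate that is O-silylated at the ester oxygen, the standard second stage in making 1,3-bis(silyloxy)dienes; the CH2 flanked by the aryloxy group and the enol ether is far more acidic than C3'–H between the two bromines, and a lithium amide (unlike an alkyllithium) does not exchange aryl bromides, so one equivalent at −78 °C should be selective.

Step 4
Reactants: 6 2-bromomalonaldehyde (2-bromopropanedial)
Product: 7 (Z)-2-bromo-3-(trimethylsilyloxy)prop-2-enal
Conditions: Me3SiCl (1.1 equiv), Et3N (1.1 equiv), CH2Cl2, 0 °C to 20 °C; pentane, filtration, concentration; used at once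
Reagents that add atoms: chlorotrimethylsilane, C[Si](C)(C)Cl
Why: 6 exists as an acidic enol (a vinylogous carboxylic acid) and is O-silylated cleanly under amine-base conditions; the product is a moisture-sensitive vinylogous silyl ester, so it is made just before use, and its double-bond geometry does not matter.

Step 5
Reactants: 5 4-(2,4-dibromophenoxy)-1-methoxy-1,3-bis(trimethylsilyloxy)buta-1,3-diene; 7 (Z)-2-bromo-3-(trimethylsilyloxy)prop-2-enal
Product: 9 methyl 5-bromo-3-(2,4-dibromophenoxy)-2-hydroxybenzoate, via open-chain enal 8 (not isolated)
Conditions: 5 (1.1 equiv), TiCl4 (1.1 equiv), CH2Cl2, 4 Å MS, −78 °C to 20 °C, 20 h; aq. HCl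
Reagents that add atoms: none
Why: TiCl4 binds the aldehyde oxygen of 7 and turns the vinylogous silyl ester into a 1,3-dielectrophile; the terminal, aryloxy-bearing carbon of 5, the most nucleophilic site of a bis(silyloxy)diene, attacks in a vinylogous Mukaiyama step and forms C5–C6, and loss of the silyloxy group gives open-chain enal 8, the same compound whether attack is 1,2 or 1,4 because 7 is symmetric. The titanium-chelated β-ketoester enolate of 8 then adds through its α-carbon to the remaining aldehyde and forms C2–C3, closing ring A by a 6-exo-trig aldol that is allowed whether the enolate is written on the ester side (enolexo) or on the ketone side (enolendo). Loss of water and enolisation of the C1 carbonyl give the aromatic salicylate, which drives the sequence. The closest known reaction type is the TiCl4-mediated (3+3) cyclocondensation of 1,3-bis(silyloxy)buta-1,3-dienes, 4-aryloxy examples included, with 3-silyloxy-2-enones and their 2-halo derivatives. No stereocentre remains, since C4 of 8 and every enol ether geometry are erased on aromatisation. The only selectivity needed is γ-attack before α-attack, which the higher terminal nucleophilicity of 5 secures. Aryl C–Br and aryl–O bonds are inert to TiCl4 at or below 20 °C.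

Step 6
Reactants: 9 methyl 5-bromo-3-(2,4-dibromophenoxy)-2-hydroxybenzoate
Product: 11 2,4-dibromo-6-(2,4-dibromophenoxy)phenol, via salicylic acid 10 (not isolated)
Conditions: NaOH (4 equiv), MeOH–H2O, 65 °C; then AcOH to pH 5, Br2 (1.05 equiv), 0 °C to 20 °C; aq. Na2S2O3
Reagents that add atoms: bromine, BrBr; sodium hydroxide, [Na+].[OH-] (its oxygen appears only in intermediate 10 and leaves with the carboxyl group)
Why: Saponification gives the salicylate anion of 10, and electrophilic bromine then attacks C2 ipso, ortho to the hydroxyl, with loss of carbon dioxide (bromodecarboxylation of a salicylic acid, as in the conversion of salicylic acid to tribromophenol by bromine water). C2 is the only hydroxyl-activated position of ring A not already occupied by bromine or aryloxy, and ring B is a deactivated aryl ether, so one equivalent in an acetate buffer should stop at 11.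

Compound list

1 | 2,4-dibromophenol | Oc1ccc(Br)cc1Br | starting material
2 | methyl 4-chloro-3-oxobutanoate | COC(=O)CC(=O)CCl | starting material
3 | methyl 4-(2,4-dibromophenoxy)-3-oxobutanoate | COC(=O)CC(=O)COc1ccc(Br)cc1Br | intermediate
4 | methyl 4-(2,4-dibromophenoxy)-3-(trimethylsilyloxy)but-2-enoate (E/Z mixture) | COC(=O)C=C(COc1ccc(Br)cc1Br)O[Si](C)(C)C | intermediate
5 | 4-(2,4-dibromophenoxy)-1-methoxy-1,3-bis(trimethylsilyloxy)buta-1,3-diene (mixture of double-bond isomers) | COC(O[Si](C)(C)C)=CC(O[Si](C)(C)C)=COc1ccc(Br)cc1Br | intermediate
6 | 2-bromomalonaldehyde (2-bromopropanedial) | O=CC(Br)C=O | starting material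
7 | (Z)-2-bromo-3-(trimethylsilyloxy)prop-2-enal | O=C/C(Br)=C/O[Si](C)(C)C | intermediate
8 | methyl (E)-6-bromo-4-(2,4-dibromophenoxy)-3,7-dioxohept-5-enoate (racemic at C4; present in the flask as titanium-bound or silylated enol forms; not isolated) | COC(=O)CC(=O)C(Oc1ccc(Br)cc1Br)/C=C(\C=O)Br | intermediate
9 | methyl 5-bromo-3-(2,4-dibromophenoxy)-2-hydroxybenzoate | COC(=O)c1cc(Br)cc(Oc2ccc(Br)cc2Br)c1O | intermediate
10 | 5-bromo-3-(2,4-dibromophenoxy)-2-hydroxybenzoic acid (formed as its sodium salt; not isolated) | OC(=O)c1cc(Br)cc(Oc2ccc(Br)cc2Br)c1O | intermediate
11 | 2,4-dibromo-6-(2,4-dibromophenoxy)phenol | Oc1c(Br)cc(Br)cc1Oc1ccc(Br)cc1Br | target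

Total step count: 6. Longest linear sequence: 5 steps (steps 1, 2, 3, 5 and 6); step 4 is a one-step side branch that joins at step 5.

Steps least certain to work

Step 5 (key step). The most likely failure is loss of the trimethylsilyl groups of 5 and 7 to adventitious HCl before the carbon–carbon bond forms. The aryloxy-substituted diene terminus is more hindered and slower than an unsubstituted one, and 7 is a very labile vinylogous silyl ester. A second risk is stalling at a hydrated, non-aromatised stage. The fallback sets out from 5 and 6 and returns at 9. Compound 6 is condensed with propan-2-ol (cat. TsOH, cyclohexane, azeotropic removal of water) to give (Z)-2-bromo-3-(propan-2-yloxy)prop-2-enal F1, an isolable vinylogous ester with no O–Si bond. F1 and 5 are then combined with TiCl4 in CH2Cl2. Addition–elimination at the alkoxy-bearing carbon, with loss of propan-2-ol, should lead to the same 8 and on to 9.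

Step 3. The most likely failure is competing deprotonation of ring B at C3', between the two bromines, by the lithium amide, followed by C-silylation or bromine migration. Partial C-silylation of the dienolate is a lesser risk. The fallback sets out from 3 and returns at 5. Both enolisable positions are silylated in one flask by soft enolisation with Me3SiOTf (2.2 equiv) and Et3N in Et2O at 0 °C, the amine–silyl triflate method for converting 1,3-dicarbonyl compounds to bis(silyloxy)dienes. No amide base is present, and no compound outside the compound list is made (F0).

Step 1. The most likely failure is slow displacement by the weakly nucleophilic, ortho-substituted phenoxide of 1, which lets self-condensation of 2 take over. The fallback sets out from 1 and returns at 3. Compound 1 is O-alkylated with ClCH2CO2H and NaOH in water at reflux to give 2-(2,4-dibromophenoxy)acetic acid F2. F2 is coupled with 2,2-dimethyl-1,3-dioxane-4,6-dione (DCC, DMAP, CH2Cl2) to give 5-[2-(2,4-dibromophenoxy)-1-hydroxyethylidene]-2,2-dimethyl-1,3-dioxane-4,6-dione F3. Heating F3 in methanol opens the dioxanedione with loss of acetone and carbon dioxide and gives 3.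

Step 6. The most likely failure is over-bromination: further electrophilic attack at C3 or C5 of ring A or at C6' of ring B, or ipso attack at C4, if the bromodecarboxylation is slower than expected in the one-pot medium. The fallback sets out from 9 and returns at 11. Compound 9 is saponified and 10 is isolated by acidification. Compound 10 is protodecarboxylated (cat. Ag2CO3, AcOH, DMSO, 120 °C, a method for ortho-substituted benzoic acids) to give 4-bromo-2-(2,4-dibromophenoxy)phenol F4. F4 is then brominated at its single free ortho position with N-bromosuccinimide (1.0 equiv, CH2Cl2, 0 °C), a faster and milder substitution than the ipso process, to give 11.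

Further compounds

F1 | step 5 | (Z)-2-bromo-3-(propan-2-yloxy)prop-2-enal | O=C/C(Br)=C/OC(C)C
F0 | step 3 | none | none
F2 | step 1 | 2-(2,4-dibromophenoxy)acetic acid | OC(=O)COc1ccc(Br)cc1Br
F3 | step 1 | 5-[2-(2,4-dibromophenoxy)-1-hydroxyethylidene]-2,2-dimethyl-1,3-dioxane-4,6-dione | CC1(C)OC(=O)C(=C(O)COc2ccc(Br)cc2Br)C(=O)O1
F4 | step 6 | 4-bromo-2-(2,4-dibromophenoxy)phenol | Oc1ccc(Br)cc1Oc1ccc(Br)cc1Br
A1 | alternative 1 | 3,5-dibromo-2H-pyran-2-one | O=c1occ(Br)cc1Br
A2 | alternative 1 | 1-(ethynyloxy)-2-methoxybenzene | COc1ccccc1OC#C
A3 | alternative 1 | 2,4-dibromo-1-(2-methoxyphenoxy)benzene | COc1ccccc1Oc1ccc(Br)cc1Br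
A4 | alternative 1 | 2-(2,4-dibromophenoxy)phenol | Oc1ccccc1Oc1ccc(Br)cc1Br
A5 | alternative 2 | 4-bromo-2-(trimethylsilyl)phenyl trifluoromethanesulfonate | C[Si](C)(C)c1cc(Br)ccc1OS(=O)(=O)C(F)(F)F
A6 | alternative 2 | 4-bromo-1,2-didehydrobenzene | BrC1=CC#CC=C1
A7 | alternative 2 | 3,5-dibromo-2-methoxyphenol | COc1c(O)cc(Br)cc1Br
A8 | alternative 2 | 1,2-dibromo-1,1,2,2-tetrachloroethane | ClC(Cl)(Br)C(Cl)(Cl)Br
A9 | alternative 2 | 1,5-dibromo-3-(2,4-dibromophenoxy)-2-methoxybenzene | COc1c(Br)cc(Br)cc1Oc1ccc(Br)cc1Br
A10 | alternative 3 | 2-(2,4-dibromophenoxy)cyclopent-2-en-1-one | O=C1CCC=C1Oc1ccc(Br)cc1Br
A11 | alternative 3 | 2-(2,4-dibromophenoxy)-3-(trimethylsilyloxy)cyclopenta-1,3-diene | C[Si](C)(C)OC1=CCC=C1Oc1ccc(Br)cc1Br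
A12 | alternative 3 | bromoform | BrC(Br)Br
A13 | alternative 3 | dibromocarbene | Br[C]Br
A14 | alternative 3 | 2-bromo-6-(2,4-dibromophenoxy)phenol | Oc1c(Br)cccc1Oc1ccc(Br)cc1Br
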